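Numbering: ring C1 (CHOAc), C2 (CH2), C3 (CHBr), C4 (CMe2), C5 (=CH), C6 (=C); side chain C7 (CHBr), C8 (CH2Cl). The target is (1R,3S,7R), with C1–OAc and C3–Br cis.
Retrosynthesis: C7–Br, C8–Cl, C1–OAc and C3–Br go back to carbinols (C7, C1 and C3 with inversion). The C5=C6 alkene goes back through a C6–C7 epoxide to an exocyclic (E)-C6=C7 alkene. The ring bond C1–C6 is then cut to an acyclic ynal, which is cut at C2–C3 (allylation) and C4–C5 (alkylation).
Enabling feature: in the only ring (carbocycle C1–C6), carbinol C1 and exocyclic stereocentre C7 are both bonded to C6. C1–C6 can therefore come from an aldehyde carbon and the inner carbon of a C6≡C7 alkyne, and the resulting 2-alkylidenecyclohexanol can pass its C1 configuration on to C7.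
Forward: C5–C8 (butynediol) is joined to C4 (isobutyronitrile), C1–C2 come from an allylborane, and the ring closes in the nickel step. After that only C–O and C–halogen chemistry and one alkene shift remain.
Stereochemistry: C3 comes from reagent-controlled allylboration, and C1 follows C3 (1,3-cis, chair-like cyclisation). C7 follows C1 by hydroxyl-directed epoxidation of the E alkene, and the C7–O bond is kept in the isomerisation. Three SN2 inversions (C3, C1, C7) then give the target descriptors.

Key step: step 8

Remark: locants C1–C8 and the descriptors quoted with them follow the numbering above, also in acyclic precursors. LDA and (+)-B-allyldiisopinocampheylborane are taken as the commercial solutions.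

Step 1
Reactants: 1 but-2-yne-1,4-diol
Product: 2 4-[(4-methoxybenzyl)oxy]but-2-yn-1-ol
Conditions: 1 (3 equiv), NaH (1 equiv), PMBCl (1 equiv), Bu4NI (cat.), THF/DMF, 0 °C → rt
Reagents that add atoms: 4-methoxybenzyl chloride, COc1ccc(CCl)cc1
Why: Williamson ether synthesis in which the symmetrical diol is used in excess over base and halide, so the reaction should stop at the mono-ether.

Step 2
Reactants: 2 4-[(4-methoxybenzyl)oxy]but-2-yn-1-ol
Product: 3 1-{[(4-bromobut-2-yn-1-yl)oxy]methyl}-4-methoxybenzene
Conditions: CBr4, PPh3, CH2Cl2, 0 °C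
Reagents that add atoms: carbon tetrabromide, BrC(Br)(Br)Br
Why: Appel bromination of a primary propargylic alcohol runs by SN2 attack of bromide on the oxyphosphonium ion under neutral conditions that leave the PMB ether and the alkyne alone.

Step 3
Reactants: 4 isobutyronitrile; 3 1-{[(4-bromobut-2-yn-1-yl)oxy]methyl}-4-methoxybenzene
Product: 6 6-[(4-methoxybenzyl)oxy]-2,2-dimethylhex-4-ynenitrile, via lithiated isobutyronitrile 5 (not isolated)
Conditions: LDA, THF, −78 °C; then 3, −78 °C → rt
Reagents that add atoms: none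
Why: SN2 alkylation of a tertiary nitrile-stabilised carbanion with a reactive primary propargylic bromide forms the C4–C5 bond and the quaternary C4 at once, and a second alkylation is impossible.

Step 4
Reactants: 6 6-[(4-methoxybenzyl)oxy]-2,2-dimethylhex-4-ynenitrile
Product: 8 6-[(4-methoxybenzyl)oxy]-2,2-dimethylhex-4-ynal, via N-alumanyl aldimine 7 (not isolated)
Conditions: DIBAL-H (1.2 equiv), CH2Cl2, −78 → −20 °C; then 1 M HCl, 0 °C
Reagents that add atoms: water, O
Why: DIBAL-H reduction of a nitrile stops at the N-aluminated imine, which dilute acid hydrolyses to the aldehyde, so the over-reduction typical of hindered esters is avoided.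

Step 5
Reactants: 8 6-[(4-methoxybenzyl)oxy]-2,2-dimethylhex-4-ynal; 9 (+)-B-allyldiisopinocampheylborane [from (−)-α-pinene]
Product: 11 (4R)-9-[(4-methoxybenzyl)oxy]-5,5-dimethylnon-1-en-7-yn-4-ol (carbinol = C3), via borinate ester 10 (not isolated)
Conditions: 9 (1.2 equiv, 1 M in pentane), Et2O, −100 → −78 °C; then 3 M NaOH, 30 % H2O2, rt
Reagents that add atoms: none
Why: Brown allylboration through a closed chair Zimmerman–Traxler transition state forms C2–C3, and the (−)-α-pinene-derived reagent adds to the face of pivalaldehyde-type aldehydes that gives the (R)-carbinol, so C3 is set by reagent control.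

Step 6
Reactants: 11 (4R)-9-[(4-methoxybenzyl)oxy]-5,5-dimethylnon-1-en-7-yn-4-ol
Product: 12 (4R)-9-[(4-methoxybenzyl)oxy]-5,5-dimethyl-4-(triethylsilyloxy)non-1-en-7-yne
Conditions: TESOTf, 2,6-lutidine, CH2Cl2, −78 → 0 °C
Reagents that add atoms: triethylsilyl triflate, CC[Si](CC)(CC)OS(=O)(=O)C(F)(F)F
Why: Silyl triflate with a hindered pyridine base silylates even a neopentylic carbinol, and TES is chosen because it can later be removed beside a TIPS ether.

Step 7
Reactants: 12 (4R)-9-[(4-methoxybenzyl)oxy]-5,5-dimethyl-4-(triethylsilyloxy)non-1-en-7-yne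
Product: 14 (3R)-8-[(4-methoxybenzyl)oxy]-4,4-dimethyl-3-(triethylsilyloxy)oct-6-ynal, via vicinal diol 13 (not isolated)
Conditions: OsO4 (2 mol %), NaIO4 (4 equiv), 2,6-lutidine (2 equiv), dioxane/H2O 3:1, rt
Reagents that add atoms: osmium tetroxide (catalytic oxygen carrier), O=[Os](=O)(=O)=O; sodium periodate (terminal oxygen source), [Na+].[O-]I(=O)(=O)=O
Why: In this Lemieux–Johnson cleavage the monosubstituted alkene is dihydroxylated far faster than the internal alkyne, periodate cleaves the diol to unveil C1 as the aldehyde, and the lutidine buffer guards against loss of the β-silyloxy group.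

Step 8
Reactants: 14 (3R)-8-[(4-methoxybenzyl)oxy]-4,4-dimethyl-3-(triethylsilyloxy)oct-6-ynal; 15 triisopropylsilane
Product: 16 (1S,3R,6E)-6-[2-(4-methoxybenzyloxy)ethylidene]-4,4-dimethyl-3-(triethylsilyloxy)-1-(triisopropylsilyloxy)cyclohexane (C1–O and C3–O cis; C8 cis to C5)
Conditions: Ni(cod)2 (10 mol %), IMes·HCl (10 mol %), KOt-Bu (10 mol %), 15 (2 equiv), THF, rt, slow addition of 14
Reagents that add atoms: none
Why: This is a nickel(0)-catalysed aldehyde–alkyne reductive coupling run intramolecularly: Ni(0) couples C1=O and C6≡C7 oxidatively to an oxanickelacyclopentene, σ-bond metathesis of Ni–O with Si–H places silicon on the C1 oxygen and hydride on nickel, and C–H reductive elimination releases the product and Ni(0). The six-membered ring closes 6-exo-dig, because the four-atom tether C2–C5 lets only the inner alkyne carbon C6 reach C1, so regiochemistry does not depend on the ligand. C1 and H add to the same side of the alkyne, which puts the C7 hydrogen cis to C1 and C8 cis to C5, that is the E alkene only. The new stereocentre C1 is controlled by C3: the flat metallacycle holds C1–O pseudo-equatorial and nearly eclipsed with C6=C7 in a chair-like array, the C3 silyloxy group stays equatorial to avoid syn-axial contacts, and the 1,3-cis (1S,3R) isomer should result. The C4 gem-dimethyl group favours the folded rotamer (Thorpe–Ingold effect), slow addition suppresses oligomerisation, and the PMB and TES ethers are inert to Ni(0) and silane. The bulky silane is chosen so that C1–O leaves the step as a TIPS ether that outlasts the TES group on C3.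

Step 9
Reactants: 16 (1S,3R,6E)-bis-silyl ether
Product: 17 (1S,3R,6E)-6-[2-(4-methoxybenzyloxy)ethylidene]-4,4-dimethyl-1-(triisopropylsilyloxy)cyclohexan-3-ol
Conditions: PPTS (0.2 equiv), MeOH/CH2Cl2, rt
Reagents that add atoms: none
Why: Acid-catalysed methanolysis distinguishes silyl ethers by the bulk at silicon, so the TES group should leave while the TIPS and PMB ethers stay, which frees only the C3 hydroxyl.

Step 10
Reactants: 17 (1S,3R,6E)-C3 alcohol
Product: 18 (1S,3S,6E)-3-bromo-6-[2-(4-methoxybenzyloxy)ethylidene]-4,4-dimethyl-1-(triisopropylsilyloxy)cyclohexane (Br trans to C1–O)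
Conditions: CBr4, P(n-Oct)3, toluene, 70 °C
Reagents that add atoms: carbon tetrabromide, BrC(Br)(Br)Br
Why: Appel-type bromination inverts C3 by SN2 attack of bromide on the oxyphosphonium ion, and although the centre is neopentylic the displacement should be viable because the equatorial leaving group of the diequatorial chair has no antiperiplanar hydrogen for E2 and the backside path runs axially on the face away from C1–O, over the C4–C5 bond and not over a methyl group.

Step 11
Reactants: 18 (1S,3S,6E)-bromo TIPS ether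
Product: 19 (1S,3S,6E)-3-bromo-6-[2-(4-methoxybenzyloxy)ethylidene]-4,4-dimethylcyclohexan-1-ol
Conditions: TBAF, AcOH (1:1), THF, 0 °C → rt
Reagents that add atoms: none
Why: Fluoride-induced desilylation frees the allylic C1 hydroxyl, and buffering with acetic acid keeps the medium non-basic so that the secondary bromide is not eliminated.

Step 12
Reactants: 19 (1S,3S,6E)-allylic alcohol
Product: 20 (1S,3S,6R,7R)-6-bromo-2-[(4-methoxybenzyloxy)methyl]-7,7-dimethyl-1-oxaspiro[2.5]octan-4-ol (C6–C7 epoxide, oxygen syn to C1–OH)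
Conditions: VO(acac)2 (5 mol %), t-BuOOH (1.5 equiv, decane), CH2Cl2, 0 °C → rt
Reagents that add atoms: tert-butyl hydroperoxide, CC(C)(C)OO
Why: In this vanadium-catalysed hydroxyl-directed epoxidation the C1 vanadate ester delivers the peroxide oxygen to the alkene face on the side of C1–OH (best from the chair with axial C1–OH and equatorial C3–Br, where that face also points away from the axial C4 methyl), and because the alkene is E this syn delivery fixes C6 as R and C7 as R.

Step 13
Reactants: 20 (1S,3S,6R,7R)-epoxy alcohol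
Product: 21 (1S,3S,6R,7R)-6-bromo-2-(hydroxymethyl)-7,7-dimethyl-1-oxaspiro[2.5]octan-4-ol
Conditions: DDQ (1.3 equiv), CH2Cl2/pH 7 buffer 10:1, 0 °C
Reagents that add atoms: none
Why: Oxidative PMB cleavage (hydride abstraction by DDQ, then hydrolysis of the oxocarbenium ion) in buffered medium spares the epoxide, the bromide and the secondary alcohol and frees C8–OH as the handle for the next step.

Step 14
Reactants: 21 (1S,3S,6R,7R)-epoxy diol
Product: 22 (1S,3S,7S)-1-(4-bromo-6-hydroxy-3,3-dimethylcyclohex-1-en-1-yl)ethane-1,2-diol (C5=C6 alkene; OH on C1, C7 and C8)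
Conditions: Ti(Oi-Pr)4 (2.2 equiv), CH2Cl2, rt → 40 °C; aq. tartaric acid work-up
Reagents that add atoms: none
Why: In this titanium(IV) isopropoxide-promoted rearrangement of a 3,3-disubstituted 2,3-epoxy alcohol to an ene-diol the alkoxide anchored on C8–O activates the oxirane, the tertiary C6–O bond breaks, and a ligand on titanium can reach only the protons on C5, the ring carbon that the E geometry placed cis to C8, so the alkene enters the ring as C5=C6 while the untouched C7–O bond keeps its configuration (now S because the CIP ranking of C6 and C8 changes).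

Step 15
Reactants: 22 (1S,3S,7S)-triol
Product: 23 (1S,5S)-5-bromo-2-[(4S)-2,2-dimethyl-1,3-dioxolan-4-yl]-4,4-dimethylcyclohex-2-en-1-ol
Conditions: Me2C(OMe)2, PPTS (cat.), CH2Cl2, rt
Reagents that add atoms: 2,2-dimethoxypropane, COC(C)(C)OC
Why: In acid-catalysed transacetalisation the terminal 1,2-diol closes the five-membered dioxolane in preference to a six-membered C1/C7 acetal, so only the C1 hydroxyl stays free.

Step 16
Reactants: 23 (1S,5S)-acetonide alcohol
Product: 24 (1R,5S)-5-bromo-2-[(4S)-2,2-dimethyl-1,3-dioxolan-4-yl]-4,4-dimethylcyclohex-2-en-1-yl acetate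
Conditions: AcOH, PPh3, DIAD, toluene, 0 °C → rt
Reagents that add atoms: acetic acid, CC(=O)O
Why: The Mitsunobu reaction inverts C1 by SN2 attack of acetate on the allylic oxyphosphonium ion, and because the SN2' terminus C5 is shielded by the adjacent C4 gem-dimethyl group it should give the (1R)-acetate directly.

Step 17
Reactants: 24 (1R,5S)-acetonide acetate
Product: 25 (1R,5S)-5-bromo-2-[(1S)-1,2-dihydroxyethyl]-4,4-dimethylcyclohex-2-en-1-yl acetate
Conditions: AcOH/H2O 4:1, 40 °C
Reagents that add atoms: none
Why: Mild aqueous acid hydrolyses the dioxolane, and acetic acid as the medium cannot exchange the C1 ester and avoids the base that would trigger acyl migration to C7–OH.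

Step 18
Reactants: 25 (1R,5S)-diol acetate
Product: 26 (1R,5S)-5-bromo-2-[(1S)-2-chloro-1-hydroxyethyl]-4,4-dimethylcyclohex-2-en-1-yl acetate
Conditions: NCS (1.05 equiv), PPh3 (1.05 equiv), THF, 0 °C → rt
Reagents that add atoms: N-chlorosuccinimide, O=C1CCC(=O)N1Cl
Why: Appel-type chlorination with the N-chlorosuccinimide/phosphine pair engages the unhindered primary hydroxyl first, so one equivalent should turn C8–OH into the chloride and leave the crowded C7 carbinol and its configuration untouched.

Step 19
Reactants: 26 (1R,5S)-chlorohydrin acetate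
Product: 27 (1R,5S)-5-bromo-2-[(1R)-1-bromo-2-chloroethyl]-4,4-dimethylcyclohex-2-en-1-yl acetate (CNP0213819.1)
Conditions: CBr4, PPh3, CH2Cl2, −20 → 0 °C
Reagents that add atoms: carbon tetrabromide, BrC(Br)(Br)Br
Why: Appel bromination in a non-ionising solvent at low temperature inverts C7 from S to R by SN2, since ionisation is held back by the β-chlorine on C8 and SN2' attack at C5 is blocked by the C4 gem-dimethyl group.

Compound list
1 | but-2-yne-1,4-diol | OCC#CCO | starting material
2 | 4-[(4-methoxybenzyl)oxy]but-2-yn-1-ol | OCC#CCOCc1ccc(OC)cc1 | intermediate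
3 | 1-{[(4-bromobut-2-yn-1-yl)oxy]methyl}-4-methoxybenzene | BrCC#CCOCc1ccc(OC)cc1 | intermediate
4 | isobutyronitrile | CC(C)C#N | starting material
5 | lithiated isobutyronitrile (not isolated) | [Li]C(C)(C)C#N | intermediate
6 | 6-[(4-methoxybenzyl)oxy]-2,2-dimethylhex-4-ynenitrile | N#CC(C)(C)CC#CCOCc1ccc(OC)cc1 | intermediate
7 | N-(diisobutylalumanyl) aldimine of 8 (not isolated) | CC(C)C[Al](CC(C)C)N=CC(C)(C)CC#CCOCc1ccc(OC)cc1 | intermediate
8 | 6-[(4-methoxybenzyl)oxy]-2,2-dimethylhex-4-ynal | O=CC(C)(C)CC#CCOCc1ccc(OC)cc1 | intermediate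
9 | (+)-B-allyldiisopinocampheylborane | C=CCB([C@H]1C[C@H]2C[C@@H]([C@@H]1C)C2(C)C)[C@H]1C[C@H]2C[C@@H]([C@@H]1C)C2(C)C | starting material
10 | diisopinocampheylborinate of 11 (not isolated) | C=CC[C@@H](OB([C@H]1C[C@H]2C[C@@H]([C@@H]1C)C2(C)C)[C@H]1C[C@H]2C[C@@H]([C@@H]1C)C2(C)C)C(C)(C)CC#CCOCc1ccc(OC)cc1 | intermediate
11 | (4R)-9-[(4-methoxybenzyl)oxy]-5,5-dimethylnon-1-en-7-yn-4-ol | C=CC[C@@H](O)C(C)(C)CC#CCOCc1ccc(OC)cc1 | intermediate
12 | (4R)-9-[(4-methoxybenzyl)oxy]-5,5-dimethyl-4-(triethylsilyloxy)non-1-en-7-yne | C=CC[C@@H](O[Si](CC)(CC)CC)C(C)(C)CC#CCOCc1ccc(OC)cc1 | intermediate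
13 | 1,2-diol from 12, both epimers at the new carbinol (not isolated) | OCC(O)C[C@@H](O[Si](CC)(CC)CC)C(C)(C)CC#CCOCc1ccc(OC)cc1 | intermediate
14 | (3R)-8-[(4-methoxybenzyl)oxy]-4,4-dimethyl-3-(triethylsilyloxy)oct-6-ynal | O=CC[C@@H](O[Si](CC)(CC)CC)C(C)(C)CC#CCOCc1ccc(OC)cc1 | intermediate
15 | triisopropylsilane | CC(C)[SiH](C(C)C)C(C)C | starting material
16 | (1S,3R,6E)-6-[2-(4-methoxybenzyloxy)ethylidene]-4,4-dimethyl-3-(triethylsilyloxy)-1-(triisopropylsilyloxy)cyclohexane | CC(C)[Si](C(C)C)(C(C)C)O[C@H]1C[C@@H](O[Si](CC)(CC)CC)C(C)(C)C/C1=C\COCc2ccc(OC)cc2 | intermediate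
17 | (1S,3R,6E)-6-[2-(4-methoxybenzyloxy)ethylidene]-4,4-dimethyl-1-(triisopropylsilyloxy)cyclohexan-3-ol | CC(C)[Si](C(C)C)(C(C)C)O[C@H]1C[C@@H](O)C(C)(C)C/C1=C\COCc2ccc(OC)cc2 | intermediate
18 | (1S,3S,6E)-3-bromo-6-[2-(4-methoxybenzyloxy)ethylidene]-4,4-dimethyl-1-(triisopropylsilyloxy)cyclohexane | CC(C)[Si](C(C)C)(C(C)C)O[C@H]1C[C@H](Br)C(C)(C)C/C1=C\COCc2ccc(OC)cc2 | intermediate
19 | (1S,3S,6E)-3-bromo-6-[2-(4-methoxybenzyloxy)ethylidene]-4,4-dimethylcyclohexan-1-ol | O[C@H]1C[C@H](Br)C(C)(C)C/C1=C\COCc2ccc(OC)cc2 | intermediate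
20 | (1S,3S,6R,7R)-6-bromo-2-[(4-methoxybenzyloxy)methyl]-7,7-dimethyl-1-oxaspiro[2.5]octan-4-ol | O[C@H]1C[C@H](Br)C(C)(C)C[C@@]12O[C@@H]2COCc3ccc(OC)cc3 | intermediate
21 | (1S,3S,6R,7R)-6-bromo-2-(hydroxymethyl)-7,7-dimethyl-1-oxaspiro[2.5]octan-4-ol | O[C@H]1C[C@H](Br)C(C)(C)C[C@@]12O[C@@H]2CO | intermediate
22 | (1S,3S,7S)-1-(4-bromo-6-hydroxy-3,3-dimethylcyclohex-1-en-1-yl)ethane-1,2-diol | O[C@H]1C[C@H](Br)C(C)(C)C=C1[C@H](O)CO | intermediate
23 | (1S,5S)-5-bromo-2-[(4S)-2,2-dimethyl-1,3-dioxolan-4-yl]-4,4-dimethylcyclohex-2-en-1-ol | O[C@H]1C[C@H](Br)C(C)(C)C=C1[C@H]2COC(C)(C)O2 | intermediate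
24 | (1R,5S)-5-bromo-2-[(4S)-2,2-dimethyl-1,3-dioxolan-4-yl]-4,4-dimethylcyclohex-2-en-1-yl acetate | CC(=O)O[C@@H]1C[C@H](Br)C(C)(C)C=C1[C@H]2COC(C)(C)O2 | intermediate
25 | (1R,5S)-5-bromo-2-[(1S)-1,2-dihydroxyethyl]-4,4-dimethylcyclohex-2-en-1-yl acetate | CC(=O)O[C@@H]1C[C@H](Br)C(C)(C)C=C1[C@H](O)CO | intermediate
26 | (1R,5S)-5-bromo-2-[(1S)-2-chloro-1-hydroxyethyl]-4,4-dimethylcyclohex-2-en-1-yl acetate | CC(=O)O[C@@H]1C[C@H](Br)C(C)(C)C=C1[C@H](O)CCl | intermediate
27 | (1R,5S)-5-bromo-2-[(1R)-1-bromo-2-chloroethyl]-4,4-dimethylcyclohex-2-en-1-yl acetate | CC(=O)O[C@@H]1C[C@H](Br)C(C)(C)C=C1[C@@H](Br)CCl | target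

Total step count: 19. Longest linear sequence: 19 steps (1 → 27).

Steps most likely to fail

Step 10 (bromide at the neopentylic C3). The displacement may be too slow. The oxyphosphonium ion could then ionise with a 1,2-shift of C5 or of a methyl group, or the hot phosphonium bromide medium could attack the silyl and benzyl ethers. In the fallback, activation and substitution are separated. Starting from 17, ClCH2SO2Cl and pyridine (CH2Cl2, 0 °C) give the chloromethanesulfonate F1, an isolable ester with a far better leaving group than a mesylate. A bromide salt (LiBr in DMF, or Bu4NBr in toluene, 40–50 °C) then displaces it with inversion, and the route is rejoined at 18.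

Step 14 (epoxide to ene-diol). The titanium alkoxide formed at C1 may compete with the one at C8 for the oxirane oxygen. Hydride or ring-carbon migration from C1 to C6, capture of C6 by isopropoxide, or no reaction at all (proton removal from the neopentylic C5 is slow) could then take over. The fallback replaces the chelation-controlled syn elimination by an ionic opening followed by an anti elimination. Starting from 21, excess TMSOTf and 2,6-lutidine (toluene, −78 °C) first cap both hydroxyls to the bis(trimethylsilyl) ether F2, which is opened in the same flask at the tertiary C6. DBU at rt then removes the C5 proton antiperiplanar to the departing oxygen and gives the tris(trimethylsilyl) ether F3. Citric acid in methanol returns the route to 22.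

Step 19 (bromide at the allylic C7). The activated carbinol may ionise, the product may undergo repeated bromide exchange, or the C1 acetate carbonyl may participate. Each of these would erode the C7 configuration. In the fallback, starting from 26, MsCl and Et3N (CH2Cl2, −40 °C) give the mesylate F4. In a separate operation one equivalent of LiBr (THF, −20 → 0 °C) displaces it. The product then never meets excess bromide or phosphonium species, and the route ends at 27.

Further compounds
F1 | step 10 | C3 chloromethanesulfonate of 17, configuration as in 17 | CC(C)[Si](C(C)C)(C(C)C)O[C@H]1C[C@@H](OS(=O)(=O)CCl)C(C)(C)C/C1=C\COCc2ccc(OC)cc2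
F2 | step 14 | C1,C8-bis(trimethylsilyl) ether of epoxy diol 21 | C[Si](C)(C)O[C@H]1C[C@H](Br)C(C)(C)C[C@@]12O[C@@H]2CO[Si](C)(C)C
F3 | step 14 | C1,C7,C8-tris(trimethylsilyl) ether of triol 22 | C[Si](C)(C)O[C@H]1C[C@H](Br)C(C)(C)C=C1[C@H](O[Si](C)(C)C)CO[Si](C)(C)C
F4 | step 19 | C7 methanesulfonate of chlorohydrin 26 | CC(=O)O[C@@H]1C[C@H](Br)C(C)(C)C=C1[C@H](OS(C)(=O)=O)CCl
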